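**Retrosynthetic overview**
- The target comes from the bicyclic α-methoxy enone acetate by 1,4-reduction; kinetic protonation sets the last stereocentre.
- The bicyclic enone acetate comes in one cascade from an ortho-quinol acetate and (E)-methyl isoeugenol: ionisation, para C–C coupling, then the key C–O bond (acetic acid adds 1,4 to the cross-conjugated dienone) and closure of the resulting enol onto the benzylic cation.
- The ortho-quinol acetate comes from methoxyeugenol by acetoxylative dearomatisation (a C–O bond).
- Ring order: the six-membered ring is the arene ring of methoxyeugenol (dearomatised in step 1); the five-membered ring closes in step 2 and completes the bicyclo[3.2.1]octane; step 3 forms no ring.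

Atom labels: C-1' to C-6' are the ring carbons of methoxyeugenol (C-1' bears the allyl group, C-4' the oxygen); C-7 is the benzylic and C-8 the methyl-bearing carbon of methyl isoeugenol.
Assumption: both starting materials are bought as flavour chemicals; the sense of induction of the chiral acid is to be established on the first run.

Step 1
Reactants: 1 4-allyl-2,6-dimethoxyphenol (methoxyeugenol)
Product: 3 1,3-dimethoxy-2-oxo-5-(prop-2-en-1-yl)cyclohexa-3,5-dien-1-yl acetate (racemic ortho-quinol acetate), via aryloxyiodane 2 (not isolated)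
Conditions: PhI(OAc)2 (1.05 equiv), CH2Cl2, −78 °C, 2 h; cold aq NaHCO3 wash; used the same day
Reagents that add atoms: (diacetoxyiodo)benzene, CC(=O)OI(OC(C)=O)c1ccccc1
Why: Wessely-type acetoxylative dearomatisation of a 2-methoxyphenol with a hypervalent iodine reagent: ligand exchange gives aryloxy-λ3-iodane 2, and in this non-ionising solvent acetate attacks the methoxy-bearing ortho carbon as iodobenzene leaves; the new stereocentre is racemic and is erased on ionisation in step 2.

Step 2
Reactants: 3 1,3-dimethoxy-2-oxo-5-(prop-2-en-1-yl)cyclohexa-3,5-dien-1-yl acetate; 4 (E)-methyl isoeugenol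
Product: 8 (1R,5S,6S,7R,8S)-6-(3,4-dimethoxyphenyl)-3,5-dimethoxy-7-methyl-4-oxo-1-(prop-2-en-1-yl)bicyclo[3.2.1]oct-2-en-8-yl acetate, via phenoxenium cation 5 (not isolated), via benzylic cation 6 (not isolated), via acetoxy enol cation 7 (not isolated)
Conditions: IDPi (5 mol%, the antipode that gives the drawn configuration; imidodiphosphorimidate Brønsted acid from two 3,3'-bis[3,5-bis(trifluoromethyl)phenyl]-BINOL units of the same hand, N-triflyl), AcOH (10 equiv), 4 (1.5 equiv, added over 2 h), 4 Å MS, CHCl3, −40 to −20 °C, 36 h
Reagents that add atoms: acetic acid, CC(=O)O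
Why: Proposed new method: a chiral-Brønsted-acid-catalysed cascade of ionisation, para C–C coupling, oxa-Michael addition and enol–cation ring closure, in which every cation is formed once and paired with the confined chiral anion. The acid ionises the quinol acetate (loss of acetic acid) to phenoxenium 5; the alkene attacks through C-8 at C-1', the only cationic ring carbon without a methoxy group and the one from which the carbonyl oxygen cannot close a dihydrobenzofuran, giving benzylic cation 6. C-8 is set in this addition under anion control and stays correctable, because 6 can lose and regain the C-8 proton before it cyclises. Acetic acid then adds 1,4 to one enone arm on the face anti to the side chain (new C-2'–O bond), and the α-methoxy enol carbon C-3' of 7 alkylates the cation on the side-chain face (C-3'–C-7 bond). Oxygen and carbon therefore add anti, so the acetoxy group points away from the aryl/methyl bridge; the methyl group ends exo (an endo methyl would eclipse C-6'); the aryl group ends endo (H-8 eclipses the aryl in the A(1,3)-minimised cation, as in cationic [5+2] adducts); the matched ion pair closes faster and gives one enantiomer. Closest known reactions: acid-promoted cationic [5+2] couplings of quinone monoketals with propenylarenes, chiral phosphoric acid-catalysed [3+2] couplings of quinone monoketals and monoimides with alkenes, IDPi-catalysed α-alkylation of enols by benzylic cations, and enantioselective oxa-Michael desymmetrisation of cyclohexa-2,5-dienones.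

Step 3
Reactants: 8 (1R,5S,6S,7R,8S)-6-(3,4-dimethoxyphenyl)-3,5-dimethoxy-7-methyl-4-oxo-1-(prop-2-en-1-yl)bicyclo[3.2.1]oct-2-en-8-yl acetate
Product: 10 (1S,3S,5S,6R,7S,8S)-7-(3,4-dimethoxyphenyl)-1,3-dimethoxy-6-methyl-2-oxo-5-(prop-2-en-1-yl)bicyclo[3.2.1]octan-8-yl acetate (the target), via silyl enol ether 9 (not isolated)
Conditions: [(Ph3P)CuH]6 (3 mol%), PhMe2SiH (1.5 equiv), toluene, 0 °C to rt; then 0.2 M HCl, THF, −20 °C
Reagents that add atoms: none
Why: Copper hydride conjugate reduction (1,4-hydrosilylation) is selective for the enone over the isolated allyl alkene, the acetate and the aryl ethers; acid hydrolysis of silyl enol ether 9 protonates C-5' from the side of the one-carbon bridge because the opposite face is covered by the endo aryl ring, which leaves the methoxy group on the aryl side as in the target.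

**Compound list**
1 | 4-allyl-2,6-dimethoxyphenol (methoxyeugenol) | C=CCc1cc(OC)c(O)c(OC)c1 | starting material
2 | (acetoxy)[2,6-dimethoxy-4-(prop-2-en-1-yl)phenoxy](phenyl)-λ3-iodane | C=CCc1cc(OC)c(OI(OC(C)=O)c2ccccc2)c(OC)c1 | intermediate
3 | 1,3-dimethoxy-2-oxo-5-(prop-2-en-1-yl)cyclohexa-3,5-dien-1-yl acetate (6-acetoxy-2,6-dimethoxy-4-allylcyclohexa-2,4-dien-1-one; racemic) | C=CCC1=CC(OC)(OC(C)=O)C(=O)C(OC)=C1 | intermediate
4 | (E)-methyl isoeugenol, 1,2-dimethoxy-4-[(1E)-prop-1-en-1-yl]benzene | C/C=C/c1ccc(OC)c(OC)c1 | starting material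
5 | 4-allyl-2,6-dimethoxyphenoxenium cation (drawn as its O-methyl oxocarbenium form) | C=CCC1=CC(=[O+]C)C(=O)C(OC)=C1 | intermediate
6 | 1-(3,4-dimethoxyphenyl)-2-[3,5-dimethoxy-4-oxo-1-(prop-2-en-1-yl)cyclohexa-2,5-dien-1-yl]propan-1-ylium (benzylic cation; C-8 configuration correctable by proton loss and return) | C=CCC1(C=C(OC)C(=O)C(OC)=C1)C(C)[CH+]c1ccc(OC)c(OC)c1 | intermediate
7 | acetoxy enol cation: acetic acid adduct of 6 at C-2' (acetate anti to the side chain; dienol at C-3'/C-4'); matched isomer shown | C=CC[C@]1(C=C(OC)C(O)=C(OC)[C@H]1OC(C)=O)[C@H](C)[CH+]c1ccc(OC)c(OC)c1 | intermediate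
8 | (1R,5S,6S,7R,8S)-6-(3,4-dimethoxyphenyl)-3,5-dimethoxy-7-methyl-4-oxo-1-(prop-2-en-1-yl)bicyclo[3.2.1]oct-2-en-8-yl acetate (aryl endo, methyl exo, acetoxy on the side of the enone bridge) | C=CC[C@]12C=C(OC)C(=O)[C@](OC)([C@H](c3ccc(OC)c(OC)c3)[C@H]1C)[C@H]2OC(C)=O | intermediate
9 | (1S,5S,6R,7S,8S)-7-(3,4-dimethoxyphenyl)-2-{[dimethyl(phenyl)silyl]oxy}-1,3-dimethoxy-6-methyl-5-(prop-2-en-1-yl)bicyclo[3.2.1]oct-2-en-8-yl acetate | C=CC[C@]12CC(OC)=C(O[Si](C)(C)c3ccccc3)[C@](OC)([C@H](c4ccc(OC)c(OC)c4)[C@H]1C)[C@H]2OC(C)=O | intermediate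
10 | (1S,3S,5S,6R,7S,8S)-7-(3,4-dimethoxyphenyl)-1,3-dimethoxy-6-methyl-2-oxo-5-(prop-2-en-1-yl)bicyclo[3.2.1]octan-8-yl acetate | C=CC[C@]12C[C@H](OC)C(=O)[C@](OC)([C@H](c3ccc(OC)c(OC)c3)[C@H]1C)[C@H]2OC(C)=O | target

**Totals**
Total step count: 3. Longest linear sequence: 3.

**Steps most likely to fail**

Step 2 (the proposed new step). Risks: the alkene may attack a methoxy-bearing carbon of 5 and close through the carbonyl oxygen, 4 may oligomerise under the acid, cation 6 may rearrange or fragment, acetic acid may add syn, the methyl-endo/aryl-exo diastereomer may form, and the ee may be low.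

Step 3. Risks: slow hydride delivery to the hindered, electron-rich enone, and protonation of C-5' from the wrong face, since the acetoxy group also flanks the enol. Fallback, setting out from 8 and coming back at 10: the one-pot catalytic reduction and hydrolysis is replaced by a stoichiometric two-stage sequence. LiBH(s-Bu)3 (THF, −78 °C) delivers hydride 1,4, and the enolate is trapped with t-BuMe2SiCl as the isolable (1S,5S,6R,7S,8S)-2-{[tert-butyl(dimethyl)silyl]oxy}-7-(3,4-dimethoxyphenyl)-1,3-dimethoxy-6-methyl-5-(prop-2-en-1-yl)bicyclo[3.2.1]oct-2-en-8-yl acetate F2. C-5' is then set in a separate, reagent-controlled low-temperature protonation (nBu4NF/AcOH, −78 °C), giving 10.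

Step 1. Risks: 3 may dimerise by Diels–Alder reaction on standing, or the allyl group may be attacked by the oxidant. The site of acetoxylation does not matter, because ortho and para quinol acetates ionise to the same cation 5. Fallback, setting out from 1 and coming back at 8: oxidation and C–C bond formation are done in one flask and the benzylic cation is stored as its acetate. 1 is oxidised with PhI(OAc)2 in CH2Cl2/(CF3)2CHOH 4:1 at −40 °C in the presence of 4 (2 equiv). Cation 5 couples at C-1', and acetate captures cation 6 to give 1-(3,4-dimethoxyphenyl)-2-[3,5-dimethoxy-4-oxo-1-(prop-2-en-1-yl)cyclohexa-2,5-dien-1-yl]propyl acetate F1 (racemic, both benzylic epimers). Under the conditions of step 2 without added 4, F1 ionises back to 6, which goes on through 7 to 8.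

**Further compounds**
F1 | step 1 | 1-(3,4-dimethoxyphenyl)-2-[3,5-dimethoxy-4-oxo-1-(prop-2-en-1-yl)cyclohexa-2,5-dien-1-yl]propyl acetate (racemic; both benzylic epimers) | C=CCC1(C=C(OC)C(=O)C(OC)=C1)C(C)C(OC(C)=O)c1ccc(OC)c(OC)c1
F2 | step 3 | (1S,5S,6R,7S,8S)-2-{[tert-butyl(dimethyl)silyl]oxy}-7-(3,4-dimethoxyphenyl)-1,3-dimethoxy-6-methyl-5-(prop-2-en-1-yl)bicyclo[3.2.1]oct-2-en-8-yl acetate | C=CC[C@]12CC(OC)=C(O[Si](C)(C)C(C)(C)C)[C@](OC)([C@H](c3ccc(OC)c(OC)c3)[C@H]1C)[C@H]2OC(C)=O
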